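Product leaves the catalyst from catalyst intermediate C, and the same intermediate also takes up reagent into the idle complex. So before the next run we ask whether to charge twice the reagent or leave it. The starting material is the limiting reagent, since the flask holds 5.00 reagent for each starting material and one is used per turn.

starting material 0.0050 M; reagent 0.0250 M; free catalyst 50 µM

    catalyst intermediate B ⇌ catalyst intermediate C (K1 = 0.52, k1 = 1.7 /s)
    catalyst intermediate C ⇌ free catalyst + product (K2 = 0.010 M, k2 = 8.1 /s)
    reagent + catalyst intermediate C ⇌ idle complex, settled at all times (K3 = 2900 /M)
    reagent + catalyst intermediate A → catalyst intermediate B (k4 = 150 /M/s)
    starting material + free catalyst ⇌ catalyst intermediate A (K5 = 650 /M, k5 = 3600 /M/s)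

- the form that holds most of the catalyst when 5.0 % of the starting material are converted (catalyst intermediate A / catalyst intermediate C / free catalyst / catalyst intermediate B / idle complex)
- its share of the catalyst then
- apparent order in reagent when 5.0 % of the starting material are converted (percent change of the rate of making product for one percent more reagent charged)
- factor on the rate of making product when 5.0 % of the starting material are converted if reagent is charged twice over

We reckon at 5.0 % conversion of the starting material, with starting material at 4.75 mM and reagent at 24.8 mM, and we leave out the return of product to free catalyst. While the forms hold steady, the share of the catalyst in a form equals the share of the time per product spent in that form, so we turn each constant into a time. The balance gives 71.8 idle complex per catalyst intermediate C, and that intermediate lasts 0.123 s per product released. This gives 8.86 s per product, the idle wait: the time a catalyst sits in the idle complex for each product it makes.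

The working round goes on with 0.826 s in catalyst intermediate B, 0.269 s in catalyst intermediate A, and 0.146 s as free catalyst, of which 0.0872 s is the price of catalyst intermediate A falling back to free catalyst and starting material. With the idle wait, each product costs 10.2 s. The idle complex therefore holds 86.9 % of the catalyst, because the idle wait is longer than the working round.

More reagent lengthens the idle wait in proportion and shortens both the time in catalyst intermediate A and the price of falling back. Our order is then −0.834, and twice the reagent gives a factor of 0.540. We leave the reagent charge as it is.

The forecast names the idle complex at 87 %, with order −0.83 and factor 0.54, on the ground that the idle complex “makes the rate fall almost inversely with reagent”. A rate that held up with twice the reagent would refute it.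

The simulation gives the idle complex at 86.8 % after 0.708 min, with order −0.83 and factor 0.541. In this flask our idle wait of 8.86 s stands against 1.34 s for the working round, and catalyst intermediate B holds 7.97 % of the catalyst. In the flask with twice the reagent our idle wait reckons to 17.7 s, and the rate stands at 0.541 of the rate with the plain charge.

(The constants stand for no real mixture; the rest is arithmetic.)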